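**Retrosynthetic overview**

1. The target is reached by acidolysis of two tert-butyl groups: the tert-butyl enol ether on the C2 oxygen and the tert-butyl ester at C15.
2. Ring A (C1, C2, C3, C4, C5, C10) comes from a ring-rearrangement metathesis of a 1-acylcyclobutene: bond C1–C2 is formed, the temporary bond C1–C4 is cut and C18 is delivered to C4. The enabling feature is that the two sp2 carbons C1 (enol CH) and C4 (carrier of the exocyclic methylene) both sit on the ring-fusion bond C5–C10, so ring A can be stored as a cis-fused cyclobutene C1=C4–C5–C10 on ring B plus a 1-alkoxyvinyl ketone chain C3–C2.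
3. The acylcyclobutene comes from the ring-fused cyclobutanone through its enol triflate and a carbonylative Stille coupling (C3 from CO, C2 from a 1-alkoxyvinyl stannane).
4. The ring B substituents are built on a bicyclic enone: C9 by two enolate alkylations on the convex face, C8 and C7 by enol triflate methylation and hydroboration, C13 by copper-catalysed asymmetric conjugate addition.
5. The bicyclic enone (C5/C10 cis) comes from a Diels–Alder reaction of 2-methylcyclobut-2-enone with a chiral 1-amino-3-siloxy diene. Ring order: four-membered ring (temporary), ring B, ring A.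

Key step: step 22

Remark on names: positions are also given by clerodane numbers (ring A = C1, C2, C3, C4, C5, C10; ring B = C5 to C10; C18 = methylene on C4; C19 = methyl on C5; C20 = methyl on C9; C17 = methyl on C8; side chain C11 to C16). β is the face of ring B that carries C19 and H-10; α is the face that carries C1 and C4.

The C2-symmetric pyrrolidine auxiliary is used as the antipode that leads to the 5S,10R series of the target.

Assumption: the (R,S) antipode of the ferrocenyl diphosphine is taken to be the one that gives 13R; otherwise its mirror image is used.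

**Step 1**
Reactants: 1 1-ethoxyprop-1-yne; 2 trichloroacetyl chloride
Product: 4 4,4-dichloro-3-ethoxy-2-methylcyclobut-2-en-1-one, via dichloroketene 3 (not isolated)
Conditions: Zn–Cu couple, Et2O, 0 °C → rt
Reagents that add atoms: none
Why: Zinc dehalogenates 2 to dichloroketene, which undergoes the thermal [2+2] cycloaddition with an alkoxyalkyne, the ketene carbonyl carbon bonding to the methyl-bearing, nucleophilic alkyne carbon.

**Step 2**
Reactants: 4 4,4-dichloro-3-ethoxy-2-methylcyclobut-2-en-1-one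
Product: 5 3-ethoxy-2-methylcyclobut-2-en-1-one
Conditions: Zn dust, AcOH, TMEDA, EtOH, 0 °C → rt
Reagents that add atoms: none
Why: Zinc-mediated reductive dehalogenation of an α,α-dichloro ketone should remove both chlorines without touching the vinylogous ester.

**Step 3**
Reactants: 5 3-ethoxy-2-methylcyclobut-2-en-1-one
Product: 7 2-methylcyclobut-2-en-1-one, via allylic alcohol 6 (not isolated)
Conditions: i-Bu2AlH, CH2Cl2, −78 °C; then 1 M HCl, 0 °C (product kept in solution)
Reagents that add atoms: water O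
Why: Stork–Danheiser transposition: 1,2-reduction of the vinylogous ester, then acid hydrolysis of the enol ether with loss of water, moves the carbonyl to the former C3 and leaves the methyl on the α-carbon of the new enone.

**Step 4**
Reactants: 8 trans-2,5-diphenylpyrrolidine of the required handedness; 9 (E)-4-methoxybut-3-en-2-one
Product: 10 (E)-4-(trans-2,5-diphenylpyrrolidin-1-yl)but-3-en-2-one
Conditions: THF, rt
Reagents that add atoms: none
Why: Addition–elimination of the secondary amine on the vinylogous ester (amine exchange) should give the E vinylogous amide.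

**Step 5**
Reactants: 10 (E)-4-(trans-2,5-diphenylpyrrolidin-1-yl)but-3-en-2-one
Product: 11 trans-1-[(1E)-3-(tert-butyldimethylsilyloxy)buta-1,3-dien-1-yl]-2,5-diphenylpyrrolidine
Conditions: KHMDS, THF, −78 °C; t-BuMe2SiCl
Reagents that add atoms: tert-butyldimethylsilyl chloride CC(C)(C)[Si](C)(C)Cl
Why: Kinetic deprotonation of the methyl ketone and O-silylation of the cross-conjugated enolate should give the 1-amino-3-siloxy diene.

**Step 6**
Reactants: 7 2-methylcyclobut-2-en-1-one; 11 trans-1-[(1E)-3-(tert-butyldimethylsilyloxy)buta-1,3-dien-1-yl]-2,5-diphenylpyrrolidine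
Product: 13 cis-6-methylbicyclo[4.2.0]oct-4-ene-3,7-dione (C19 methyl β; H-10 β), via silyl enol ether cycloadduct 12 (not isolated)
Conditions: toluene, −20 °C → rt; then aq. HF, MeCN, 0 °C
Reagents that add atoms: none
Why: Diels–Alder reaction of the strained cyclobutenone with the electron-rich aminosiloxy diene, in which the nucleophilic diene terminus bonds to the β-carbon C10, suprafacial addition fixes C19 and H-10 cis, and the C2-symmetric pyrrolidine blocks one diene face and so sets the absolute configuration at C5 and C10; fluoride then frees the C8 ketone and the amine leaves by β-elimination.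

**Step 7**
Reactants: 13 cis-6-methylbicyclo[4.2.0]oct-4-ene-3,7-dione
Product: 14 cis-7,7-dimethoxy-6-methylbicyclo[4.2.0]oct-4-en-3-one
Conditions: HC(OMe)3, MeOH, PPTS (cat.), rt
Reagents that add atoms: trimethyl orthoformate COC(OC)OC
Why: Acid-catalysed ketalisation should be much faster at the strained cyclobutanone than at the conjugated enone carbonyl, so only C4 is masked.

**Step 8**
Reactants: 14 cis-7,7-dimethoxy-6-methylbicyclo[4.2.0]oct-4-en-3-one
Product: 15 7,7-dimethoxy-2,6-dimethylbicyclo[4.2.0]oct-4-en-3-one (new methyl on C9; β epimer expected as the main one)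
Conditions: LDA, THF, −78 °C; MeI, −78 → −20 °C
Reagents that add atoms: iodomethane CI
Why: Kinetic α'-enolate alkylation at C9, the only enolisable position of the cyclohexenone; the configuration at C9 is of no consequence because the centre is planarised again in step 9.

**Step 9**
Reactants: 15 7,7-dimethoxy-2,6-dimethylbicyclo[4.2.0]oct-4-en-3-one
Product: 16 2-allyl-7,7-dimethoxy-2,6-dimethylbicyclo[4.2.0]oct-4-en-3-one (C9: allyl β; C20 methyl α)
Conditions: LDA, THF/DMPU, −78 °C; allyl bromide, −78 → 0 °C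
Reagents that add atoms: allyl bromide C=CCBr
Why: Second enolate alkylation creating the quaternary C9: allyl bromide should approach the enolate on the convex β face, anti to the cyclobutane carbon C1 on the neighbouring C10, so that allyl is β and C20 is α.

**Step 10**
Reactants: 16 2-allyl-7,7-dimethoxy-2,6-dimethylbicyclo[4.2.0]oct-4-en-3-one
Product: 17 2-allyl-7,7-dimethoxy-2,6-dimethylbicyclo[4.2.0]oct-3-en-3-yl trifluoromethanesulfonate
Conditions: LiBH(s-Bu)3, THF, −78 °C; then N-(5-chloro-2-pyridyl)triflimide, −78 → 0 °C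
Reagents that add atoms: N-(5-chloropyridin-2-yl)-1,1,1-trifluoro-N-(trifluoromethylsulfonyl)methanesulfonamide FC(F)(F)S(=O)(=O)N(c1ccc(Cl)cn1)S(=O)(=O)C(F)(F)F
Why: Conjugate (1,4) hydride reduction of the β-unsubstituted enone gives the C7=C8 enolate regiospecifically, and O-triflation in the same flask fixes it as the enol triflate.

**Step 11**
Reactants: 17 2-allyl-7,7-dimethoxy-2,6-dimethylbicyclo[4.2.0]oct-3-en-3-yl trifluoromethanesulfonate
Product: 18 2-allyl-7,7-dimethoxy-2,3,6-trimethylbicyclo[4.2.0]oct-3-ene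
Conditions: Me2Zn, Pd(PPh3)4 (5 mol %), THF, 0 °C → rt
Reagents that add atoms: dimethylzinc C[Zn]C
Why: Negishi cross-coupling of the enol triflate under zerovalent palladium catalysis should install C17 on C8.

**Step 12**
Reactants: 18 2-allyl-7,7-dimethoxy-2,3,6-trimethylbicyclo[4.2.0]oct-3-ene
Product: 19 2-(3-hydroxypropyl)-7,7-dimethoxy-2,3,6-trimethylbicyclo[4.2.0]octan-4-ol (C7 hydroxyl β; C17 methyl α)
Conditions: BH3·THF (excess), THF, 0 °C → rt; then NaOH, H2O2, 0 °C → rt
Reagents that add atoms: hydrogen peroxide OO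
Why: Hydroboration–oxidation: syn, anti-Markovnikov addition to the trisubstituted ring alkene from the β face (the α face is shielded by the axial C20 methyl and the cyclobutane) should set 7β-OH and 8β-H together, while the allyl group gives the primary alcohol.

**Step 13**
Reactants: 19 2-(3-hydroxypropyl)-7,7-dimethoxy-2,3,6-trimethylbicyclo[4.2.0]octan-4-ol
Product: 20 3-(4-hydroxy-7,7-dimethoxy-2,3,6-trimethylbicyclo[4.2.0]octan-2-yl)propanal
Conditions: TEMPO (cat.), PhI(OAc)2, CH2Cl2, rt
Reagents that add atoms: none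
Why: Oxoammonium (TEMPO) oxidation should be selective for the primary alcohol over the hindered secondary one.

**Step 14**
Reactants: 20 3-(4-hydroxy-7,7-dimethoxy-2,3,6-trimethylbicyclo[4.2.0]octan-2-yl)propanal
Product: 21 S-ethyl (E)-5-(4-hydroxy-7,7-dimethoxy-2,3,6-trimethylbicyclo[4.2.0]octan-2-yl)pent-2-enethioate
Conditions: Ph3P=CHC(O)SEt, CH2Cl2, rt
Reagents that add atoms: S-ethyl 2-(triphenylphosphoranylidene)ethanethioate CCSC(=O)C=P(c1ccccc1)(c1ccccc1)c1ccccc1
Why: Wittig olefination with a stabilised ylide should give the E α,β-unsaturated thioester.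

**Step 15**
Reactants: 21 S-ethyl (E)-5-(4-hydroxy-7,7-dimethoxy-2,3,6-trimethylbicyclo[4.2.0]octan-2-yl)pent-2-enethioate
Product: 22 S-ethyl (E)-5-(4-acetoxy-7,7-dimethoxy-2,3,6-trimethylbicyclo[4.2.0]octan-2-yl)pent-2-enethioate
Conditions: Ac2O, pyridine, DMAP (cat.), CH2Cl2, rt
Reagents that add atoms: acetic anhydride CC(=O)OC(C)=O
Why: Nucleophile-catalysed acylation of the secondary alcohol installs the C7 acetate of the target before any group appears that would compete for it.

**Step 16**
Reactants: 22 S-ethyl (E)-5-(4-acetoxy-7,7-dimethoxy-2,3,6-trimethylbicyclo[4.2.0]octan-2-yl)pent-2-enethioate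
Product: 23 S-ethyl (3R)-5-(4-acetoxy-7,7-dimethoxy-2,3,6-trimethylbicyclo[4.2.0]octan-2-yl)-3-methylpentanethioate
Conditions: MeMgBr, CuBr·SMe2 (5 mol %), (R)-1-[(S)-2-(diphenylphosphino)ferrocenyl]ethyldicyclohexylphosphine (6 mol %), t-BuOMe, −75 °C
Reagents that add atoms: methylmagnesium bromide C[Mg]Br
Why: Copper-catalysed asymmetric conjugate addition of a methyl Grignard reagent to an E α,β-unsaturated thioester, in which the ferrocenyl diphosphine controls the face and sets C13 (R) independently of the remote ring stereocentres.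

**Step 17**
Reactants: 23 S-ethyl (3R)-5-(4-acetoxy-7,7-dimethoxy-2,3,6-trimethylbicyclo[4.2.0]octan-2-yl)-3-methylpentanethioate
Product: 24 tert-butyl (3R)-5-(4-acetoxy-7,7-dimethoxy-2,3,6-trimethylbicyclo[4.2.0]octan-2-yl)-3-methylpentanoate
Conditions: AgOCOCF3, t-BuOH, 2,6-lutidine, MeCN, rt → 40 °C
Reagents that add atoms: tert-butanol CC(C)(C)O
Why: Thiophilic silver activation makes the thioester an acyl donor (acyl transfer to tert-butanol) without touching acetate or ketal, and gives an ester that is inert in steps 19 and 21.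

**Step 18**
Reactants: 24 tert-butyl (3R)-5-(4-acetoxy-7,7-dimethoxy-2,3,6-trimethylbicyclo[4.2.0]octan-2-yl)-3-methylpentanoate
Product: 25 tert-butyl (3R)-5-(4-acetoxy-2,3,6-trimethyl-7-oxobicyclo[4.2.0]octan-2-yl)-3-methylpentanoate
Conditions: PPTS, acetone/H2O, 50 °C
Reagents that add atoms: water O
Why: Acid-catalysed ketal hydrolysis under conditions too mild for the tert-butyl ester and the acetate.

**Step 19**
Reactants: 25 tert-butyl (3R)-5-(4-acetoxy-2,3,6-trimethyl-7-oxobicyclo[4.2.0]octan-2-yl)-3-methylpentanoate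
Product: 26 tert-butyl (3R)-5-[4-acetoxy-2,3,6-trimethyl-7-(trifluoromethylsulfonyloxy)bicyclo[4.2.0]oct-7-en-2-yl]-3-methylpentanoate (cyclobutenyl triflate, C4(OTf)=C1)
Conditions: LiHMDS, THF, −78 °C; N-(5-chloro-2-pyridyl)triflimide
Reagents that add atoms: N-(5-chloropyridin-2-yl)-1,1,1-trifluoro-N-(trifluoromethylsulfonyl)methanesulfonamide FC(F)(F)S(=O)(=O)N(c1ccc(Cl)cn1)S(=O)(=O)C(F)(F)F
Why: Kinetic enolisation and O-triflation of the cyclobutanone, which has α-hydrogens only at C1 and is far more acidic than the two esters, should give the enol triflate.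

**Step 20**
Reactants: 27 tert-butyl vinyl ether
Product: 28 tributyl(1-tert-butoxyvinyl)stannane
Conditions: t-BuLi, THF, −78 → 0 °C; Bu3SnCl, −78 °C → rt
Reagents that add atoms: tributyltin chloride CCCC[Sn](Cl)(CCCC)CCCC
Why: α-Lithiation of the vinyl ether and trapping with the tin chloride (directed metalation, then stannylation) gives the 1-alkoxyvinyl stannane.

**Step 21**
Reactants: 26 cyclobutenyl triflate; 28 tributyl(1-tert-butoxyvinyl)stannane
Product: 29 tert-butyl (3R)-5-[4-acetoxy-7-(2-tert-butoxyacryloyl)-2,3,6-trimethylbicyclo[4.2.0]oct-7-en-2-yl]-3-methylpentanoate (1-acylcyclobutene)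
Conditions: Pd(PPh3)4 (5 mol %), LiCl, CO (1 atm), THF, 55 °C
Reagents that add atoms: carbon monoxide [C-]#[O+]
Why: Carbonylative Stille coupling: oxidative addition at the enol triflate, CO insertion and transmetalation from the vinyl stannane should give the cross-conjugated ketone, with C3 coming from CO.

**Step 22**
Reactants: 29 1-acylcyclobutene
Product: 30 tert-butyl 7β-acetoxy-2-tert-butoxy-3-oxo-5,10-cis-cleroda-1,4(18)-dien-15-oate
Conditions: second-generation Hoveyda–Grubbs catalyst (10 mol %), toluene (0.005 M), 80 °C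
Reagents that add atoms: none
Why: Ring-rearrangement metathesis (ring-opening then ring-closing olefin metathesis): a ruthenium methylidene adds to the strained cyclobutene C1=C4 so that its CH2 ends on the acyl-bearing C4 (becoming C18) and the metal carbene sits on C1, and this carbene then attacks the pendant 1-alkoxyvinyl group, forming C1=C2 and releasing the methylidene for the next turnover. The closest known reaction types are the tandem ring-opening/ring-closing metathesis of cyclobutene-1-carbonyl compounds that carry a tethered alkene, and ring-closing metathesis onto 2-alkoxyacrylate-type olefins. Ring A is closed in a six-membered ring-closing metathesis mode (carbene carbon C1 joined to the internal carbon C2 of the 1,1-disubstituted olefin), while the four-membered ring is opened and its strain release should make the cascade irreversible. No new stereocentre is formed: C5 and C10 keep the cis relation fixed earlier by the cyclobutane, and C1=C2 can only be Z inside the six-membered ring. The step needs regioselective opening (CH2 to C4, carbene on C1) and ring closure in preference to oligomerisation; the first is secured by the substitution pattern of the cyclobutene (C1–H is open, C4 is fully substituted and acyl-bearing, so a disubstituted acyl carbene is avoided), the second by high dilution and by the fact that the alkoxyvinyl group, the only other olefin in the molecule, sits at six-ring distance.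

**Step 23**
Reactants: 30 tert-butyl 7β-acetoxy-2-tert-butoxy-3-oxo-5,10-cis-cleroda-1,4(18)-dien-15-oate
Product: 31 (5S,7S,8S,9R,10R,13R)-7-acetoxy-2-hydroxy-3-oxocleroda-1,4(18)-dien-15-oic acid
Conditions: CF3CO2H, CH2Cl2, 0 °C → rt
Reagents that add atoms: none
Why: Acidolysis: both tert-butyl groups should leave as the tert-butyl cation (E1), unveiling the C2 enol of the diosphenol and the C15 acid while the acetate and the exocyclic enone survive.

**Compound list**

1 | 1-ethoxyprop-1-yne | CCOC#CC | starting material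
2 | trichloroacetyl chloride | ClC(Cl)(Cl)C(Cl)=O | starting material
3 | dichloroketene | ClC(Cl)=C=O | intermediate
4 | 4,4-dichloro-3-ethoxy-2-methylcyclobut-2-en-1-one | CCOC1=C(C)C(=O)C1(Cl)Cl | intermediate
5 | 3-ethoxy-2-methylcyclobut-2-en-1-one | CCOC1=C(C)C(=O)C1 | intermediate
6 | 3-ethoxy-2-methylcyclobut-2-en-1-ol (racemic) | CCOC1=C(C)C(O)C1 | intermediate
7 | 2-methylcyclobut-2-en-1-one | CC1=CCC1=O | intermediate
8 | trans-2,5-diphenylpyrrolidine (one enantiomer; pyrrolidine stereochemistry not shown here or in 10–12) | N1C(c2ccccc2)CCC1c1ccccc1 | starting material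
9 | (E)-4-methoxybut-3-en-2-one | CO/C=C/C(C)=O | starting material
10 | (E)-4-(trans-2,5-diphenylpyrrolidin-1-yl)but-3-en-2-one | CC(=O)/C=C/N1C(c2ccccc2)CCC1c1ccccc1 | intermediate
11 | trans-1-[(1E)-3-(tert-butyldimethylsilyloxy)buta-1,3-dien-1-yl]-2,5-diphenylpyrrolidine | C=C(O[Si](C)(C)C(C)(C)C)/C=C/N1C(c2ccccc2)CCC1c1ccccc1 | intermediate
12 | 3-(tert-butyldimethylsilyloxy)-6-methyl-5-(trans-2,5-diphenylpyrrolidin-1-yl)bicyclo[4.2.0]oct-3-en-7-one (cis-fused; amino group α) | O=C1C[C@@H]2CC(O[Si](C)(C)C(C)(C)C)=C[C@H](N3C(c4ccccc4)CCC3c3ccccc3)[C@]12C | intermediate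
13 | cis-6-methylbicyclo[4.2.0]oct-4-ene-3,7-dione (C19 methyl and H-10 β) | O=C1C[C@@H]2CC(=O)C=C[C@]12C | intermediate
14 | cis-7,7-dimethoxy-6-methylbicyclo[4.2.0]oct-4-en-3-one | COC1(OC)C[C@@H]2CC(=O)C=C[C@]12C | intermediate
15 | 7,7-dimethoxy-2,6-dimethylbicyclo[4.2.0]oct-4-en-3-one (2-methyl β) | COC1(OC)C[C@@H]2[C@@H](C)C(=O)C=C[C@]12C | intermediate
16 | 2-allyl-7,7-dimethoxy-2,6-dimethylbicyclo[4.2.0]oct-4-en-3-one (allyl β, C20 methyl α) | COC1(OC)C[C@@H]2[C@@](C)(CC=C)C(=O)C=C[C@]12C | intermediate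
17 | 2-allyl-7,7-dimethoxy-2,6-dimethylbicyclo[4.2.0]oct-3-en-3-yl trifluoromethanesulfonate | COC1(OC)C[C@@H]2[C@@](C)(CC=C)C(OS(=O)(=O)C(F)(F)F)=CC[C@]12C | intermediate
18 | 2-allyl-7,7-dimethoxy-2,3,6-trimethylbicyclo[4.2.0]oct-3-ene | COC1(OC)C[C@@H]2[C@@](C)(CC=C)C(C)=CC[C@]12C | intermediate
19 | 2-(3-hydroxypropyl)-7,7-dimethoxy-2,3,6-trimethylbicyclo[4.2.0]octan-4-ol (C7 hydroxyl β, C17 methyl α) | COC1(OC)C[C@@H]2[C@@](C)(CCCO)[C@H](C)[C@@H](O)C[C@]12C | intermediate
20 | 3-(4-hydroxy-7,7-dimethoxy-2,3,6-trimethylbicyclo[4.2.0]octan-2-yl)propanal | COC1(OC)C[C@@H]2[C@@](C)(CCC=O)[C@H](C)[C@@H](O)C[C@]12C | intermediate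
21 | S-ethyl (E)-5-(4-hydroxy-7,7-dimethoxy-2,3,6-trimethylbicyclo[4.2.0]octan-2-yl)pent-2-enethioate | COC1(OC)C[C@@H]2[C@@](C)(CC/C=C/C(=O)SCC)[C@H](C)[C@@H](O)C[C@]12C | intermediate
22 | S-ethyl (E)-5-(4-acetoxy-7,7-dimethoxy-2,3,6-trimethylbicyclo[4.2.0]octan-2-yl)pent-2-enethioate | COC1(OC)C[C@@H]2[C@@](C)(CC/C=C/C(=O)SCC)[C@H](C)[C@@H](OC(C)=O)C[C@]12C | intermediate
23 | S-ethyl (3R)-5-(4-acetoxy-7,7-dimethoxy-2,3,6-trimethylbicyclo[4.2.0]octan-2-yl)-3-methylpentanethioate | COC1(OC)C[C@@H]2[C@@](C)(CC[C@@H](C)CC(=O)SCC)[C@H](C)[C@@H](OC(C)=O)C[C@]12C | intermediate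
24 | tert-butyl (3R)-5-(4-acetoxy-7,7-dimethoxy-2,3,6-trimethylbicyclo[4.2.0]octan-2-yl)-3-methylpentanoate | COC1(OC)C[C@@H]2[C@@](C)(CC[C@@H](C)CC(=O)OC(C)(C)C)[C@H](C)[C@@H](OC(C)=O)C[C@]12C | intermediate
25 | tert-butyl (3R)-5-(4-acetoxy-2,3,6-trimethyl-7-oxobicyclo[4.2.0]octan-2-yl)-3-methylpentanoate | O=C1C[C@@H]2[C@@](C)(CC[C@@H](C)CC(=O)OC(C)(C)C)[C@H](C)[C@@H](OC(C)=O)C[C@]12C | intermediate
26 | tert-butyl (3R)-5-[4-acetoxy-2,3,6-trimethyl-7-(trifluoromethylsulfonyloxy)bicyclo[4.2.0]oct-7-en-2-yl]-3-methylpentanoate | O=S(=O)(OC1=C[C@@H]2[C@@](C)(CC[C@@H](C)CC(=O)OC(C)(C)C)[C@H](C)[C@@H](OC(C)=O)C[C@]12C)C(F)(F)F | intermediate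
27 | tert-butyl vinyl ether | C=COC(C)(C)C | starting material
28 | tributyl(1-tert-butoxyvinyl)stannane | C=C(OC(C)(C)C)[Sn](CCCC)(CCCC)CCCC | intermediate
29 | tert-butyl (3R)-5-[4-acetoxy-7-(2-tert-butoxyacryloyl)-2,3,6-trimethylbicyclo[4.2.0]oct-7-en-2-yl]-3-methylpentanoate | C=C(OC(C)(C)C)C(=O)C1=C[C@@H]2[C@@](C)(CC[C@@H](C)CC(=O)OC(C)(C)C)[C@H](C)[C@@H](OC(C)=O)C[C@]12C | intermediate
30 | tert-butyl 7β-acetoxy-2-tert-butoxy-3-oxo-5,10-cis-cleroda-1,4(18)-dien-15-oate | C=C1C(=O)C(OC(C)(C)C)=C[C@@H]2[C@@](C)(CC[C@@H](C)CC(=O)OC(C)(C)C)[C@H](C)[C@@H](OC(C)=O)C[C@]12C | intermediate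
31 | (5S,7S,8S,9R,10R,13R)-7-acetoxy-2-hydroxy-3-oxocleroda-1,4(18)-dien-15-oic acid | C=C1C(=O)C(O)=C[C@@H]2[C@@](C)(CC[C@@H](C)CC(=O)O)[C@H](C)[C@@H](OC(C)=O)C[C@]12C | target

**Step count and risks**

Total step count: 23. Longest linear sequence: 20 steps (steps 1–3, 6–19, 21–23).

Steps most likely to fail:

Step 22 (key step). The ruthenium carbene may be held up on the alkoxy-substituted olefin as an unreactive heteroatom-stabilised carbene, or the hindered, acyl-substituted cyclobutene may open so slowly that oligomerisation wins. The fallback keeps the C1–C2 closure but makes it an aldol condensation, and it sets out from 26, whose cyclobutene is not yet deactivated by the acyl group. Ring-opening cross-metathesis with ethylene (second-generation Grubbs catalyst, ethylene, CH2Cl2) should give the vinyl enol triflate F6. Nozaki–Hiyama–Kishi coupling with (tert-butyldimethylsilyloxy)acetaldehyde (CrCl2, cat. NiCl2, DMF) should give the allylic alcohol F7, and Dess–Martin periodinane the enone F8. Dihydroxylation of the electron-richer vinyl group and glycol cleavage (cat. OsO4, NMO; then NaIO4) should give the keto aldehyde F9. Intramolecular aldol addition and dehydration (LiHMDS, THF, −78 °C; then MsCl, Et3N, DBU) should give the silyl-protected diosphenol F10. CF3CO2H in wet CH2Cl2 then removes the silyl group and the tert-butyl ester, and the route is rejoined at 31.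

Step 6. The α-methyl group of 7 may slow the cycloaddition, and the auxiliary may discriminate the two diene faces poorly, so that 13 is formed with low enantiomeric purity. The fallback sets out from 7 and replaces auxiliary control by catalyst control. 2-(Triisopropylsilyloxy)buta-1,3-diene F1 (from but-3-en-2-one, i-Pr3SiOTf, Et3N) should add to 7 under a chiral oxazaborolidinium triflimide Lewis acid (CH2Cl2, −78 °C) to give the silyl enol ether F2. Saegusa–Ito oxidation (Pd(OAc)2, MeCN) then gives the enone, and the route is rejoined at 13.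

Step 12. Borane may add to the ring alkene from the α face, which would invert C7 and C8 together. The fallback puts both centres under thermodynamic control and sets out from 18. After the hydroboration the primary alcohol of the diol mixture is silylated (t-BuMe2SiCl, imidazole), which gives, beside the silyl ether of 19, the 7α-hydroxy-8β-methyl isomer F3. Dess–Martin oxidation and base equilibration at C8 (K2CO3, MeOH) should give the ketone F4 with the equatorial 8α-methyl group. Reduction under equilibrating electron-transfer conditions (SmI2, H2O, Et3N, THF) should give the equatorial 7β-alcohol F5. Bu4NF removes the silyl group and the route is rejoined at 19.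

**Further compounds**

F1 | step 6 | 2-(triisopropylsilyloxy)buta-1,3-diene | C=CC(=C)O[Si](C(C)C)(C(C)C)C(C)C
F2 | step 6 | cis-6-methyl-3-(triisopropylsilyloxy)bicyclo[4.2.0]oct-3-en-7-one | O=C1C[C@@H]2CC(O[Si](C(C)C)(C(C)C)C(C)C)=CC[C@]12C
F3 | step 12 | 2-[3-(tert-butyldimethylsilyloxy)propyl]-7,7-dimethoxy-2,3,6-trimethylbicyclo[4.2.0]octan-4-ol, 7α-hydroxy-8β-methyl isomer | COC1(OC)C[C@@H]2[C@@](C)(CCCO[Si](C)(C)C(C)(C)C)[C@@H](C)[C@H](O)C[C@]12C
F4 | step 12 | 2-[3-(tert-butyldimethylsilyloxy)propyl]-7,7-dimethoxy-2,3,6-trimethylbicyclo[4.2.0]octan-4-one, 8α-methyl | COC1(OC)C[C@@H]2[C@@](C)(CCCO[Si](C)(C)C(C)(C)C)[C@H](C)C(=O)C[C@]12C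
F5 | step 12 | 2-[3-(tert-butyldimethylsilyloxy)propyl]-7,7-dimethoxy-2,3,6-trimethylbicyclo[4.2.0]octan-4-ol, 7β-hydroxy-8α-methyl isomer | COC1(OC)C[C@@H]2[C@@](C)(CCCO[Si](C)(C)C(C)(C)C)[C@H](C)[C@@H](O)C[C@]12C
F6 | step 22 | tert-butyl (3R)-5-{3-acetoxy-1,2,5-trimethyl-5-[1-(trifluoromethylsulfonyloxy)vinyl]-6-vinylcyclohexyl}-3-methylpentanoate | C=C[C@@H]1[C@@](C)(CC[C@@H](C)CC(=O)OC(C)(C)C)[C@H](C)[C@@H](OC(C)=O)C[C@]1(C)C(=C)OS(=O)(=O)C(F)(F)F
F7 | step 22 | tert-butyl (3R)-5-{3-acetoxy-5-[4-(tert-butyldimethylsilyloxy)-3-hydroxybut-1-en-2-yl]-1,2,5-trimethyl-6-vinylcyclohexyl}-3-methylpentanoate (mixture at the carbinol carbon) | C=C[C@@H]1[C@@](C)(CC[C@@H](C)CC(=O)OC(C)(C)C)[C@H](C)[C@@H](OC(C)=O)C[C@]1(C)C(=C)C(O)CO[Si](C)(C)C(C)(C)C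
F8 | step 22 | tert-butyl (3R)-5-{3-acetoxy-5-[4-(tert-butyldimethylsilyloxy)-3-oxobut-1-en-2-yl]-1,2,5-trimethyl-6-vinylcyclohexyl}-3-methylpentanoate | C=C[C@@H]1[C@@](C)(CC[C@@H](C)CC(=O)OC(C)(C)C)[C@H](C)[C@@H](OC(C)=O)C[C@]1(C)C(=C)C(=O)CO[Si](C)(C)C(C)(C)C
F9 | step 22 | tert-butyl (3R)-5-{3-acetoxy-5-[4-(tert-butyldimethylsilyloxy)-3-oxobut-1-en-2-yl]-6-formyl-1,2,5-trimethylcyclohexyl}-3-methylpentanoate | O=C[C@@H]1[C@@](C)(CC[C@@H](C)CC(=O)OC(C)(C)C)[C@H](C)[C@@H](OC(C)=O)C[C@]1(C)C(=C)C(=O)CO[Si](C)(C)C(C)(C)C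
F10 | step 22 | tert-butyl 7β-acetoxy-2-(tert-butyldimethylsilyloxy)-3-oxo-5,10-cis-cleroda-1,4(18)-dien-15-oate | C=C1C(=O)C(O[Si](C)(C)C(C)(C)C)=C[C@@H]2[C@@](C)(CC[C@@H](C)CC(=O)OC(C)(C)C)[C@H](C)[C@@H](OC(C)=O)C[C@]12C
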